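The plan rests on cutting the C3–C4 bond of ring A (C1–C5, C10; labdane numbering). The feature exploited is the gem-dimethyl quaternary carbon C4 beside the ring-fusion carbon C5. It is read as the terminus of a cyclopentylcarbinyl-to-cyclohexyl shift. In the key step a CMe2OH group on the angular carbon C5 of a cis-hydrindanone ionises and C3 migrates from C5 to C4. The five-membered ring thereby becomes ring A, with a 5-ene set β,γ to the C8 ketone. The precursor is a Robinson-type hydrindanone whose angular ester carbon becomes C4 and whose sacrificial C5 centre has already fixed C10. The 5-en-8-one then delivers H5, O6 and C17.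

Key step: step 6

Remark: the labdane numbering of the target is kept for every intermediate (ring A C1–C5/C10, ring B C5–C10, C17 on C8, chain C11–C16), also while C4 is still exocyclic.
Assumption: of the two pseudo-enantiomeric cinchona catalysts, the one that delivers (S)-3 is used.

Step 1
Reactants: 1 methyl 2-oxocyclopentane-1-carboxylate; 2 but-3-en-2-one
Product: 3 methyl (1S)-2-oxo-1-(3-oxobutyl)cyclopentane-1-carboxylate
Conditions: 6′-OH cinchona catalyst (cupreine/cupreidine 9-O-aryl ether, 5 mol %), CH2Cl2, −20 °C
Reagents that add atoms: none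
Why: Catalytic asymmetric Michael addition of a cyclic β-keto ester to an enone under bifunctional cinchona catalysis, in which the ion-paired enolate is open on one face only, should set the quaternary carbon C5 as S; this centre is a relay that later controls C10 and is then sacrificed.

Step 2
Reactants: 3 methyl (1S)-2-oxo-1-(3-oxobutyl)cyclopentane-1-carboxylate
Product: 4 methyl (3aS)-6-oxo-1,2,3,4,5,6-hexahydro-3aH-indene-3a-carboxylate
Conditions: p-TsOH·H2O (cat.), toluene, reflux, Dean–Stark
Reagents that add atoms: none
Why: Acid-catalysed intramolecular aldol condensation (second half of a Robinson annulation), in which only attack of the methyl carbon C9 on the ring ketone C10 closes an unstrained six-membered ring, while C5 bears no hydrogen and the acidic medium avoids retro-Michael erosion of its configuration.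

Step 3
Reactants: 4 methyl (3aS)-6-oxo-1,2,3,4,5,6-hexahydro-3aH-indene-3a-carboxylate
Product: 8 methyl (3aS,7aS)-7a-methyl-7-methylidene-6-oxooctahydro-1H-indene-3a-carboxylate, via lithium enolate 5 (not isolated), via Mannich base 6 (not isolated), via methiodide 7 (not isolated)
Conditions: Me2CuLi (MeLi, CuI), Et2O, −20 °C; Me2N=CH2+ I−, THF, −78 °C → rt; MeI, Et2O; aq NaHCO3, CH2Cl2
Reagents that add atoms: lithium dimethylcuprate [Li+].C[Cu-]C; dimethyl(methylidene)ammonium iodide (Eschenmoser's salt) C[N+](C)=C.[I-]
Why: Conjugate addition of a Gilman cuprate to the bicyclic enone gives the cis-hydrindanone, methyl being delivered to C10 on the face of the angular ester because the trans-hydrindane transition state is strained, so C5 sets C10 as S; the regiodefined C8–C9 enolate is then trapped in a Mannich reaction and Hofmann-type elimination of the quaternised amine gives the exocyclic enone (C9=C11).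

Step 4
Reactants: 8 methyl (3aS,7aS)-7a-methyl-7-methylidene-6-oxooctahydro-1H-indene-3a-carboxylate
Product: 9 methyl (3aS,7aS)-7-(but-3-yn-1-yl)-7a-methyl-6-oxooctahydro-1H-indene-3a-carboxylate (C9 epimers)
Conditions: allenyl-SnBu3, TiCl4, CH2Cl2, −78 °C; aq NaHCO3
Reagents that add atoms: tributyl(propa-1,2-dienyl)stannane C=C=C[Sn](CCCC)(CCCC)CCCC
Why: Lewis-acid-mediated conjugate propargylation of an enone by an allenylstannane (SE2′, Sakurai-type) should add the three-carbon unit to the unhindered exocyclic C11; the C9 centre formed on protonation is left undefined because it stays epimerisable until step 7.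

Step 5
Reactants: 9 methyl (3aS,7aS)-7-(but-3-yn-1-yl)-7a-methyl-6-oxooctahydro-1H-indene-3a-carboxylate
Product: 11 (3aS,7aS)-4-(but-3-yn-1-yl)-7a-(2-hydroxypropan-2-yl)-3a-methyloctahydro-5H-inden-5-one (C9 epimers), via potassium enolate 10 (not isolated)
Conditions: KHMDS (1.1 equiv), THF, −78 °C; MeLi (excess), −78 °C → rt; aq NH4Cl
Reagents that add atoms: methyllithium [Li]C
Why: The ketone is masked in the flask as its enolate (and the alkyne as its acetylide), so that double addition of methyllithium is confined to the angular ester and turns the ester carbon into the carbinol carbon C4 bearing both methyl groups, without touching a stereocentre.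

Step 6
Reactants: 11 (3aS,7aS)-4-(but-3-yn-1-yl)-7a-(2-hydroxypropan-2-yl)-3a-methyloctahydro-5H-inden-5-one
Product: 12 (8aS)-1-(but-3-yn-1-yl)-5,5,8a-trimethyl-1,5,6,7,8,8a-hexahydronaphthalen-2(3H)-one (5-en-8-one, C9 epimers)
Conditions: p-TsOH·H2O (10 mol %), toluene, 80 °C, 4 Å MS
Reagents that add atoms: none
Why: Protonation and loss of water from the tertiary carbinol gives the exocyclic cation at C4, the C3–C5 σ-bond of the cyclopentane migrates to it, and the new tertiary cation at C5 loses H6 to give the 5-ene. The closest known reaction type is the Wagner–Meerwein ring expansion of cyclopentylcarbinyl cations (in biosynthesis the dammarenyl-to-baccharenyl D-ring enlargement), and because C5 carries no hydrogen the usual competing 1,2-hydride shift is excluded. No ring is closed by cyclisation: ring A arises by 1,2-shift enlargement of the ring C1–C2–C3–C5–C10 through insertion of C4, which brings both methyl groups with it. No stereocentre is created; the relay centre C5 is erased, C10 is untouched and C5–H is rewritten in step 7. The step needs migration of C3 rather than C6 or C10: C6 is β to the carbonyl group and its shift would enlarge ring B to a cycloheptanone, a shift of C10 would give a bridgehead cation in a bicyclo[4.3.1]decane, whereas the shift of C3 releases cyclopentane strain and the congestion of two adjacent quaternary carbons. Elimination to the isopropenyl compound is reversible under the conditions, and any 12 that the acid already conjugates converges with it in step 7.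

Step 7
Reactants: 12 (8aS)-1-(but-3-yn-1-yl)-5,5,8a-trimethyl-1,5,6,7,8,8a-hexahydronaphthalen-2(3H)-one
Product: 14 (5R,6S,7S,9S,10R)-6,7-epoxy-8-ketone (epoxide oxygen anti to the C10 methyl group; trans-decalin; equatorial but-3-ynyl chain at C9), via conjugated enone 13 (not isolated)
Conditions: 30 % H2O2, NaOH (cat.), MeOH, 0 °C → rt, degassed
Reagents that add atoms: hydrogen peroxide OO
Why: Hydroxide moves the double bond into conjugation through the dienolate, C5 being protonated reversibly so that the more stable trans-decalin (H5 anti to the axial C10 methyl group) prevails, and Weitz–Scheffer epoxidation drains this enone, hydroperoxide attacking C6 on the face away from the two syn-axial methyl groups on C4 and C10, which sets C6 and C7; the same base equilibrates C9 to the equatorial side chain.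

Step 8
Reactants: 14 (5R,6S,7S,9S,10R)-6,7-epoxy-8-ketone
Product: 16 (5R,6R,9S,10S)-6-hydroxy-7-ene 17-dimethyl acetal bearing the but-3-ynyl chain at C9, via epoxy enol ether 15 (not isolated)
Conditions: Ph3P+CH2OMe Cl−, KHMDS, THF, 0 °C → rt; crude 15: PPTS (cat.), MeOH, 0 °C
Reagents that add atoms: (methoxymethyl)triphenylphosphonium chloride COC[P+](c1ccccc1)(c1ccccc1)c1ccccc1.[Cl-]; methanol CO
Why: Wittig methoxymethylenation of the ketone adds C17, and under mild acid the enol ether pushes open the allylic C7–O bond of the epoxide (vinylogous ring opening), so that the C7=C8 double bond forms, the C6–O bond keeps its configuration and methanol caps the oxocarbenium ion as the acetal that masks the aldehyde.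

Step 9
Reactants: 16 (5R,6R,9S,10S)-6-hydroxy-7-ene 17-dimethyl acetal
Product: 17 (5R,6R,9S,10S)-16-acetoxy-13-ketone (chain C9–CH2CH2–CO–CH2OAc), acetal and 6-OH unchanged
Conditions: (Mor-DalPhos)AuNTf2 (5 mol %), 8-methylquinoline N-oxide, AcOH, PhCl, rt
Reagents that add atoms: 8-methylquinoline N-oxide Cc1cccc2ccc[n+]([O-])c12; acetic acid CC(=O)O
Why: Oxidative gold catalysis, in which N-oxide attack on the gold-activated terminal alkyne gives an α-oxo gold carbene at C16 that is intercepted by acetic acid (O–H insertion), delivers the C13 ketone and the C16 acetate regiospecifically under conditions that should spare the acetal, the allylic alcohol and the trisubstituted alkene.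

Step 10
Reactants: 17 (5R,6R,9S,10S)-16-acetoxy-13-ketone
Product: 19 methyl (2E)-3-(acetoxymethyl)-5-[(1S,4R,4aR,8aS)-2-formyl-4-hydroxy-5,5,8a-trimethyl-1,4,4a,5,6,7,8,8a-octahydronaphthalen-1-yl]pent-2-enoate (target), via acetal enoate 18 (not isolated)
Conditions: Ph3P=CHCO2Me, toluene, 90 °C; then PPTS (cat.), acetone–H2O, rt
Reagents that add atoms: methyl (triphenylphosphoranylidene)acetate COC(=O)C=P(c1ccccc1)(c1ccccc1)c1ccccc1; water O
Why: Wittig olefination with a stabilised ylide, which reacts with the activated α-acyloxy ketone and places the ester trans to the CH2O branch of such ketones (13E, the minor 13Z isomer being removed by chromatography), is followed by mild hydrolysis of the allylic acetal, which releases the enal without touching C6 or C9.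

Compound list
1 | methyl 2-oxocyclopentane-1-carboxylate | COC(=O)C1CCCC1=O | starting material
2 | but-3-en-2-one (methyl vinyl ketone) | CC(=O)C=C | starting material
3 | methyl (1S)-2-oxo-1-(3-oxobutyl)cyclopentane-1-carboxylate | CC(=O)CC[C@@]1(C(=O)OC)CCCC1=O | intermediate
4 | methyl (3aS)-6-oxo-1,2,3,4,5,6-hexahydro-3aH-indene-3a-carboxylate | O=C1CC[C@@]2(C(=O)OC)CCCC2=C1 | intermediate
5 | lithium C8–C9 enolate of the cis-fused 10-methyl keto ester (not isolated) | C1=C([O-])CC[C@@]2(C(=O)OC)CCC[C@@]12C.[Li+] | intermediate
6 | C9 (dimethylamino)methyl ketone, Mannich base, C9 undefined (not isolated) | CN(C)CC1C(=O)CC[C@@]2(C(=O)OC)CCC[C@@]12C | intermediate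
7 | methiodide of 6 (not isolated) | C[N+](C)(C)CC1C(=O)CC[C@@]2(C(=O)OC)CCC[C@@]12C.[I-] | intermediate
8 | methyl (3aS,7aS)-7a-methyl-7-methylidene-6-oxooctahydro-1H-indene-3a-carboxylate | C=C1C(=O)CC[C@@]2(C(=O)OC)CCC[C@@]12C | intermediate
9 | methyl (3aS,7aS)-7-(but-3-yn-1-yl)-7a-methyl-6-oxooctahydro-1H-indene-3a-carboxylate, C9 epimers | C#CCCC1C(=O)CC[C@@]2(C(=O)OC)CCC[C@@]12C | intermediate
10 | potassium C7–C8 enolate of 9 (not isolated) | C#CCCC1C([O-])=CC[C@@]2(C(=O)OC)CCC[C@@]12C.[K+] | intermediate
11 | (3aS,7aS)-4-(but-3-yn-1-yl)-7a-(2-hydroxypropan-2-yl)-3a-methyloctahydro-5H-inden-5-one, C9 epimers | C#CCCC1C(=O)CC[C@@]2(C(C)(C)O)CCC[C@@]12C | intermediate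
12 | (8aS)-1-(but-3-yn-1-yl)-5,5,8a-trimethyl-1,5,6,7,8,8a-hexahydronaphthalen-2(3H)-one, C9 epimers | C#CCCC1C(=O)CC=C2C(C)(C)CCC[C@@]12C | intermediate
13 | (1S,4aR,8aR)-1-(but-3-yn-1-yl)-5,5,8a-trimethyl-4a,5,6,7,8,8a-hexahydronaphthalen-2(1H)-one (not isolated) | C#CCC[C@@H]1C(=O)C=C[C@@H]2C(C)(C)CCC[C@@]12C | intermediate
14 | (5R,6S,7S,9S,10R)-6,7-epoxide of 13, oxygen anti to the C10 methyl group | C#CCC[C@@H]1C(=O)[C@H]3O[C@H]3[C@@H]2C(C)(C)CCC[C@@]12C | intermediate
15 | 8(17)-methoxymethylidene derivative of 14, E/Z mixture at C8=C17 (not isolated) | C#CCC[C@@H]1C(=COC)[C@H]3O[C@H]3[C@@H]2C(C)(C)CCC[C@@]12C | intermediate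
16 | (5R,6R,9S,10S)-9-(but-3-ynyl)-6-hydroxy-7-ene 17-dimethyl acetal | C#CCC[C@@H]1C(C(OC)OC)=C[C@@H](O)[C@@H]2C(C)(C)CCC[C@@]12C | intermediate
17 | (5R,6R,9S,10S)-16-acetoxy-13-oxo 17-dimethyl acetal | CC(=O)OCC(=O)CC[C@@H]1C(C(OC)OC)=C[C@@H](O)[C@@H]2C(C)(C)CCC[C@@]12C | intermediate
18 | 17-dimethyl acetal of the target, 13E (not isolated) | COC(=O)/C=C(\CC[C@@H]1C(C(OC)OC)=C[C@@H](O)[C@@H]2C(C)(C)CCC[C@@]12C)COC(C)=O | intermediate
19 | methyl (2E)-3-(acetoxymethyl)-5-[(1S,4R,4aR,8aS)-2-formyl-4-hydroxy-5,5,8a-trimethyl-1,4,4a,5,6,7,8,8a-octahydronaphthalen-1-yl]pent-2-enoate | COC(=O)/C=C(\CC[C@@H]1C(C=O)=C[C@@H](O)[C@@H]2C(C)(C)CCC[C@@]12C)COC(C)=O | target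

Total step count: 10. Longest linear sequence: 10.

Steps most likely to fail

Step 6. The C4 cation may merely lose a proton to the isopropenyl group. Repeated re-protonation may let methyl groups wander from C4 or C10 to C5. The C5–C6 bond may also fragment through the enol in a retro-Michael sense. The fallback sets out from 11. Syn-elimination with the Burgess reagent gives the cis-fused isopropenyl ketone F1. The C4 cation is then generated from the 1,1-disubstituted alkene without Brønsted acid, by cobalt-salen hydrogen-atom transfer and oxidation (silane, N-fluoro-2,4,6-collidinium triflate; radical–polar crossover). The terminal alkyne is the slower hydrogen-atom acceptor. The collidine that is liberated removes H6 at once, so the alkene is not re-protonated. The route is rejoined at 12.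

Step 7. Three things can go wrong here:
- γ-Protonation at the hindered C5 may be slow.
- The dienolate may be oxidised.
- Facial selectivity at C6 may be poor, because the stereoelectronically preferred axial attack of hydroperoxide lies on the methyl-shielded face.

The fallback sets out from 12. DBU in toluene conjugates it to 13, which is now isolated. Wittig methoxymethylenation of 13 gives the 17-methoxy-6,8(17)-diene F2. m-CPBA in NaHCO3-buffered methanol then oxidises the distal C6=C7 bond in a sterically ruled, electrophilic sense (vinylogous Rubottom oxidation). The enol ether opens the epoxide and methanol caps C17. The route is rejoined at 16, so that 14 and 15 are bypassed.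

Step 5. Proton exchange between the enolate and the intermediate methyl ketone may unmask the C8 ketone towards methyllithium, or may stall the addition at the acetyl stage. The fallback sets out from 9. The ketone is covalently protected (1,2-bis(trimethylsilyloxy)ethane, TMSOTf) as the ethylene ketal ester F3. Methyllithium with CeCl3 converts it into the ethylene ketal carbinol F4. PPTS in aqueous acetone removes the ketal without ionising the carbinol. The route is rejoined at 11.

Further compounds
F1 | step 6 | (3aS,7aR)-4-(but-3-yn-1-yl)-3a-methyl-7a-(prop-1-en-2-yl)octahydro-5H-inden-5-one, C9 epimers | C#CCCC1C(=O)CC[C@@]2(C(C)=C)CCC[C@@]12C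
F2 | step 7 | 8(17)-methoxymethylidene derivative of 13 (17-methoxy-6,8(17)-diene, E/Z mixture at C8=C17) | C#CCC[C@@H]1C(=COC)C=C[C@@H]2C(C)(C)CCC[C@@]12C
F3 | step 5 | ethylene ketal of 9 | C#CCCC1C2(OCCO2)CC[C@@]3(C(=O)OC)CCC[C@@]13C
F4 | step 5 | ethylene ketal of 11 | C#CCCC1C2(OCCO2)CC[C@@]3(C(C)(C)O)CCC[C@@]13C
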